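One ratio is followed here: side product A plus side product B over target, as fractions of the charge.

| setting | south | west | south-west | green | grey |
|---|---|---|---|---|---|
| starting material | 0.81 M | 1.1 M | 1.8 M | 0.81 M | 0.81 M |
| remark | run made earlier | run made earlier | run made earlier | one stirred flow tank at steady state, fed with the mixture as stated, mean residence time 2.0 min | everything together in a closed stirred flask, run for 2.0 min |
| time |  |  |  |  | 2.0 min |

south run (percent of the starting material charged)

| time / s | target / % | side product A / % | side product B / % |
|---|---|---|---|
| 10.0 | 38.3 | 10.9 | 1.4 |
| 15.0 | 43.3 | 12.7 | 2.6 |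
| 25.0 | 47.8 | 14.4 | 4.0 |
| 40.0 | 51.1 | 14.7 | 4.9 |
| 80.0 | 53.8 | 16.2 | 7.0 |
| 120 | 52.9 | 14.5 | 7.0 |

west run (percent of the starting material charged)

| time / min | target / % | side product A / % | side product B / % |
|---|---|---|---|
| 0.417 | 44.7 | 13.6 | 3.2 |
| 0.833 | 48.1 | 12.6 | 4.7 |
| 1.33 | 48.2 | 14.2 | 6.8 |
| 1.50 | 48.6 | 14.6 | 6.7 |
| 2.00 | 48.7 | 14.4 | 5.8 |
| 2.50 | 49.0 | 15.6 | 6.5 |

south-west run (percent of the starting material charged)

| time / min | target / % | side product A / % | side product B / % |
|---|---|---|---|
| 0.200 | 32.2 | 10.1 | 1.4 |
| 0.333 | 36.7 | 11.8 | 3.3 |
| 0.500 | 39.3 | 11.3 | 4.5 |
| 0.833 | 40.4 | 12.9 | 5.7 |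
| 1.33 | 41.9 | 12.7 | 5.2 |
| 2.50 | 42.3 | 12.0 | 6.4 |

(standard deviation of a reading: 0.5 percentage points)

- the stated concentrations are those of everything mixed, before any reaction; amounts are the same in each set-up
- the earlier runs were read with a standard deviation of 0.5 percentage points
- the earlier runs were made in a closed, stirred flask

* the set-up with the highest share of target in all that became target or side product A or side product B, at the outlet or at the end ("none" if the first two lie within 2 percentage points) (green / grey / none)
* share of target in all that became target or side product A or side product B, at the outlet or at the end, green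
* share of target in all that became target or side product A or side product B, at the outlet or at the end, grey

At the last reading of each run this ratio is:

south: 0.406
west: 0.451
south-west: 0.435

The side ratio, the mean of these readings, is 0.431: that much side product stands beside one part of target. The share asked, the selectivity to target, is one over one plus this ratio:

share = 69.9 %

The starting concentration grows by a factor 2.22 across the runs, and the ratio at the last reading lies between 0.406 and 0.451. Time does move it. The south run reads 0.321 at 10.0 s and 0.431 at 80.0 s, earlier than grey's 2.0 min. So this reckoning puts grey at the share above. Of green's outlet, 8.00 % is younger than that first reading. This reckoning gives that portion the share of the first reading, 75.7 %, and so lifts green above grey by about 0.46 percentage points, less than the margin of 2 points, and answers none.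

The forecast gives 71.5 % for green (range 69.5 % to 74.5 %), 70.3 % for grey (range 69 % to 71.5 %), and none: “The tank raises total yield, but barely changes the share.”

Green gives 70.8 % and grey 70.0 %, so the answer is none; as side ratios these are 0.412 and 0.429.

    2 starting material → homo dimer (k = 0.0640 M⁻¹ s⁻¹)
    starting material ⇌ intermediate (K = 0.960, k = 0.0360 s⁻¹)
    starting material → side product A (k = 0.0270 s⁻¹)
    starting material → target (k = 0.0920 s⁻¹)
    intermediate → side product B (k = 0.0200 s⁻¹)

Striking out the homo dimer step leaves green's share unchanged. With the conversion into intermediate struck out both ways, grey's share is 77.3 %. That is a side ratio of 0.294, lower than the carried 0.431 by 0.137.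

The runs are simulated for substances that don't exist; scatter was added.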